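**Target:** the SMILES encodes all-trans isolariciresinol, an aryltetralin lignan, with CIP configuration (1R,2S,3S). The 2,3-bis(hydroxymethyl) groups are trans, the 1-aryl group is trans to the 2-CH2OH, and the ring carries 7-OH/6-OMe.

**Assumptions:**
- The (R)-diphenylprolinol TMS ether gives the (S)-Michael adduct, by analogy with Hayashi-type nitromethane additions to enals. If the sense is reversed, use the (S)-catalyst.
- Free phenols are carried unprotected throughout.

## Retrosynthetic overview
1. The diol comes from reducing a hydroxy-aldehyde. The C3–CH2OH carbon is carried as CH2NO2 (masked formyl, released by a Nef reaction).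
2. The only new ring is the tetralin ring. It closes last, forming the C1–C8a bond by intramolecular hydroarylation of an α-arylidene aldehyde.
3. C3 is set first; C1 and C2 are relayed from it to the all-equatorial, all-trans arrangement.
4. The α-arylidene aldehyde comes from aldol condensation of vanillin with a γ-nitroaldehyde.
5. The γ-nitroaldehyde comes from organocatalytic Michael addition of MeNO2 to a 4-arylbutenal, which sets C3. The enal comes from cross-metathesis of eugenol with acrolein.

## Route

**Step 1**
- Reactants: 1 eugenol (4-allyl-2-methoxyphenol); 2 acrolein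
- Product: 3 (E)-4-(4-hydroxy-3-methoxyphenyl)but-2-enal
- Conditions: Hoveyda–Grubbs II (5 mol%), 1,4-benzoquinone (10 mol%), acrolein (5 equiv), CH2Cl2, 40 °C
- Reagents that add atoms: none beyond the listed reactants
- Why: Olefin cross-metathesis of a terminal allylarene with an electron-poor partner gives the E-enal, and the quinone suppresses allyl-to-propenyl isomerisation.

**Step 2**
- Reactants: 3 enal; 4 nitromethane
- Product: 5 (S)-3-[(4-hydroxy-3-methoxyphenyl)methyl]-4-nitrobutanal
- Conditions: (R)-Ph2C(OTMS)-pyrrolidine (10 mol%), PhCO2H (10 mol%), MeNO2 (10 equiv), MeOH, 0 °C to rt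
- Reagents that add atoms: none beyond the listed reactants
- Why: Hayashi–Jørgensen iminium-catalysed Michael addition. The bulky silyl ether blocks one face of the E-iminium, so MeNO2 adds to the other face of the β-carbon and sets the C3 stereocentre as (S).

**Step 3**
- Reactants: 5 nitroaldehyde; 6 vanillin (4-hydroxy-3-methoxybenzaldehyde)
- Product: 7 (E)-3-(4-hydroxy-3-methoxyphenyl)-2-[(S)-1-(4-hydroxy-3-methoxyphenyl)-3-nitropropan-2-yl]prop-2-enal
- Conditions: pyrrolidine (20 mol%), AcOH (20 mol%), vanillin (2 equiv), MeCN, 4 Å MS, 50 °C
- Reagents that add atoms: none beyond the listed reactants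
- Why: Enamine-mediated crossed aldol condensation at the only enolisable α-CH2, with dehydration to the conjugated E-α-arylidene aldehyde. The β-stereocentre (C3) is untouched.

**Step 4**
- Reactants: 7
- Product: 8 (1R,2S,3S)-7-hydroxy-1-(4-hydroxy-3-methoxyphenyl)-6-methoxy-3-(nitromethyl)-1,2,3,4-tetrahydronaphthalene-2-carbaldehyde (trans,trans)
- Conditions: pyrrolidine (20 mol%), TFA (1.2 equiv), HFIP (0.02 M), 45 °C
- Reagents that add atoms: none (8 is an isomer of 7)
- Why: Proposed new method: amine/Brønsted-acid (iminium) catalysed 6-endo intramolecular Friedel–Crafts hydroarylation of an α,β-disubstituted β-(4-hydroxyaryl)enal by an unactivated dialkoxyarene.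
  - Mechanism: the iminium (or O-protonated enal) puts positive charge on benzylic C1 as a p-quinone-methide-type cation. The ring carbon para to OMe attacks C1 through a chair-like transition state in which the aryl and CH2NO2 groups are pseudo-equatorial, so C1 is set relative to C3. The resulting enamine is protonated and equilibrates, so the 2-CHO ends up equatorial, trans to both neighbours.
  - Closest known reactions: iminium-catalysed Friedel–Crafts of indoles and pyrroles, and acid cyclisation of 7-hydroxy-dibenzylbutanes to aryltetralins.

**Step 5**
- Reactants: 8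
- Product: 9 (1R,2S,3S)-2-(hydroxymethyl)-3-(nitromethyl)-1-(4-hydroxy-3-methoxyphenyl)-6-methoxy-tetralin-7-ol
- Conditions: NaBH4 (0.6 equiv), MeOH, −10 °C, 20 min
- Reagents that add atoms: none
- Why: Chemoselective aldehyde reduction. The nitroalkane survives, and removing the CHO now prevents cyclic nitrone or pyrroline formation in the next step. No stereocentre is changed.

**Step 6**
- Reactants: 9
- Product: 10 (1R,2S,3S)-hydroxy-aldehyde, which exists largely as the trans-fused lactol: 3-formyl-2-(hydroxymethyl) analogue of 9
- Conditions: TiCl3 (6 equiv, 15% aq.), NH4OAc buffer (pH ~6), THF/H2O, rt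
- Reagents that add atoms: water, O
- Why: McMurry reductive Nef reaction. Nitro is reduced to the imine or oxime and hydrolysed to the aldehyde under non-oxidising conditions that spare the phenols. The C3 configuration is retained because the trans arrangement is also the thermodynamic one.

**Step 7**
- Reactants: 10
- Product: 11 target, (1R,2S,3S)-isolariciresinol-type diol
- Conditions: NaBH4 (4 equiv), MeOH, 0 °C to rt
- Reagents that add atoms: none
- Why: Borohydride reduces the open-chain aldehyde (in equilibrium with the lactol) to give the 2,3-bis(hydroxymethyl) diol. No stereocentre is altered.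

## Compound list
| No. | Name | SMILES | Role |
|---|---|---|---|
| 1 | eugenol | C=CCc1ccc(O)c(OC)c1 | starting material |
| 2 | acrolein | C=CC=O | starting material |
| 3 | (E)-4-(4-hydroxy-3-methoxyphenyl)but-2-enal | O=C/C=C/Cc1ccc(O)c(OC)c1 | intermediate |
| 4 | nitromethane | C[N+](=O)[O-] | starting material |
| 5 | (S)-3-(4-hydroxy-3-methoxybenzyl)-4-nitrobutanal | O=CC[C@@H](C[N+](=O)[O-])Cc1ccc(O)c(OC)c1 | intermediate |
| 6 | vanillin | O=Cc1ccc(O)c(OC)c1 | starting material |
| 7 | α-arylidene aldehyde (S,E) | O=C/C(=C/c1ccc(O)c(OC)c1)[C@@H](C[N+](=O)[O-])Cc1ccc(O)c(OC)c1 | intermediate |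
| 8 | trans,trans-tetralin nitro-aldehyde (1R,2S,3S) | COc1cc([C@@H]2c3cc(O)c(OC)cc3C[C@H](C[N+](=O)[O-])[C@H]2C=O)ccc1O | intermediate |
| 9 | tetralin nitro-alcohol (1R,2S,3S) | COc1cc([C@@H]2c3cc(O)c(OC)cc3C[C@H](C[N+](=O)[O-])[C@H]2CO)ccc1O | intermediate |
| 10 | tetralin hydroxy-aldehyde (lactol tautomer) (1R,2S,3S) | COc1cc([C@@H]2c3cc(O)c(OC)cc3C[C@H](C=O)[C@H]2CO)ccc1O | intermediate |
| 11 | target (1R,2S,3S) | COc1cc([C@@H]2c3cc(O)c(OC)cc3C[C@H](CO)[C@H]2CO)ccc1O | target |

**Total steps:** 7. **Longest linear sequence:** 7 steps (eugenol to target; vanillin joins at Step 3).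

## Three steps most likely to fail
1. **Step 4 (the proposed new step).** The push–pull p-hydroxycinnamaldehyde iminium may be too stabilised to react, or C1 diastereoselectivity may be modest.
   - Fallback (known chemistry): form the TMS enol ether of 5 and run a Mukaiyama aldol with vanillin (TBS-protected, TiCl4, −78 °C). Then ionise the benzylic carbinol with TFA, as in classical cyclolignan cyclisations. This uses an sp3-configured C2 cation route instead of enal hydroarylation.
2. **Step 3.** Amine/base conditions on the γ-nitroaldehyde with electron-rich vanillin may give poor conversion, retro-Michael loss of the nitroalkane, or erosion of C3 stereochemistry.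
   - Fallback: switch to the classical lactone route. Do a Hayashi Michael of 3-(4-hydroxy-3-methoxyphenyl)propanal onto nitroethylene. Then reduce the aldehyde and convert CH2CH2NO2 to the lactone by Nef then oxidation, giving a 3-benzyl-γ-butyrolactone. Follow with an LDA aldol with O-benzylvanillin, TFA cyclisation and LiAlH4/H2-Pd, which avoids any nitro-aldehyde condensation.
3. **Step 6.** The reductive Nef of a primary nitroalkane can stop at the oxime or over-reduce to the amine, and free phenols may complicate Ti(III) work-up.
   - Fallback: use formaldehyde N,N-dimethylhydrazone instead of MeNO2 in Step 2 (diarylprolinol-catalysed aza-enamine conjugate addition). This carries the C3 branch as CH=N–NMe2, which is unmasked to the aldehyde with NaIO4 or CuCl2 before the last reduction.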